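**Strategy.** The enolised trione ring A (spiro C1, C2=O, C3–acetyl, C4–OH, C5 diprenyl, C6=O) is disconnected at C1–C2 and C5–C6 and closed last on a finished trans-hydrindane (rings B and C), made from (R)-linalool by intramolecular Diels–Alder reaction. The key step exploits that C3, C4 and the acetyl group are an enolised β-diketone, i.e. an unmasked 3,5-dimethylisoxazole. In one pot the hydrindane ester enolate is C-acylated by 3,5-dimethylisoxazole-4-carbonyl chloride on its equatorial face (setting spiro C1 anti to the axial ring B methyl); the isoxazole 5-methyl is then metalated and attacks the ester, closing ring A. Diprenylation at C5, N–O cleavage and desilylation follow.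

Key step: step 7

Remark: the β-triketone is one compound with rapidly interconverting enol forms and is drawn in the enol form of the target structure; (R)-(−)-linalool supplies the absolute configuration.

Step 1
Reactants: 1 (R)-linalool
Product: 2 (2E,6R)-2,6-dimethylocta-2,7-diene-1,6-diol
Conditions: SeO2 (0.3 equiv), tBuOOH (3 equiv), salicylic acid (0.1 equiv), CH2Cl2, rt
Reagents that add atoms: tert-butyl hydroperoxide, CC(C)(C)OO; selenium dioxide (catalytic oxygen carrier), O=[Se]=O
Why: Selenium dioxide allylic oxidation (ene reaction, then [2,3]-sigmatropic shift) should attack the (E)-methyl of the trisubstituted alkene, since the vinyl group has no allylic hydrogen and the carbinol stereocentre is not touched.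

Step 2
Reactants: 2 (2E,6R)-2,6-dimethylocta-2,7-diene-1,6-diol; 3 methyl (triphenylphosphoranylidene)acetate
Product: 5 methyl (2E,4E,8R)-8-hydroxy-4,8-dimethyldeca-2,4,9-trienoate, via enal 4 (not isolated)
Conditions: MnO2 (15 equiv), 3 (1.3 equiv), CH2Cl2, rt
Reagents that add atoms: methyl (triphenylphosphoranylidene)acetate (3), COC(=O)C=P(c1ccccc1)(c1ccccc1)c1ccccc1
Why: Tandem MnO2 oxidation–Wittig olefination: MnO2 oxidises only the primary allylic alcohol and the stabilised ylide traps the enal in situ to give the (2E) alkene.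

Step 3
Reactants: 5 methyl (2E,4E,8R)-8-hydroxy-4,8-dimethyldeca-2,4,9-trienoate
Product: 6 methyl (1R,3aR,6S,7aS)-1-hydroxy-1,4-dimethyl-2,3,3a,6,7,7a-hexahydro-1H-indene-6-carboxylate
Conditions: toluene (0.01 M), BHT (0.1 equiv), 190 °C, sealed tube
Reagents that add atoms: none
Why: Thermal intramolecular Diels–Alder reaction of a 1,3,8-nonatriene (dienoate diene, vinyl dienophile): the exo-tether transition state, expected to be favoured because the internal diene methyl clashes with the tether in the cis-fused alternative, gives the trans ring fusion, the C8 carbinol places its methyl pseudo-equatorial (cis to H-7a) and its hydroxyl pseudo-axial on the forming cyclopentane and so fixes C3a and C7a, and suprafacial addition to the E,E-diene puts the ester cis to C3 (pseudo-axial, 6S).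

Step 4
Reactants: 6 methyl (1R,3aR,6S,7aS)-1-hydroxy-1,4-dimethyl-2,3,3a,6,7,7a-hexahydro-1H-indene-6-carboxylate
Product: 8 methyl (1R,3aR,4S,7aS)-1,4-dihydroxy-1,4-dimethyl-2,3,3a,4,7,7a-hexahydro-1H-indene-6-carboxylate, via epoxide 7 (not isolated)
Conditions: mCPBA (1.1 equiv), CH2Cl2, 0 °C; then DBU (3 equiv), 0 °C to rt
Reagents that add atoms: 3-chloroperoxybenzoic acid (mCPBA), O=C(OO)c1cccc(Cl)c1
Why: Prilezhaev epoxidation of the only alkene should occur anti to the pseudo-axial C6 ester, on the face of H-3a (the C1 hydroxyl on that face may assist), and DBU then opens the β,γ-epoxy ester by E1cB elimination, which leaves the new C4–O bond untouched and so sets C4 with hydroxyl equatorial and methyl axial.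

Step 5
Reactants: 8 methyl (1R,3aR,4S,7aS)-1,4-dihydroxy-1,4-dimethyl-2,3,3a,4,7,7a-hexahydro-1H-indene-6-carboxylate
Product: 9 methyl (1R,3aR,4R,7aS)-1,4-dihydroxy-1,4-dimethyloctahydro-1H-indene-6-carboxylate (either C6 epimer serves)
Conditions: H2 (1 atm), Pd/C (10 wt% palladium on carbon), EtOAc, rt
Reagents that add atoms: none
Why: Heterogeneous hydrogenation saturates the conjugated trisubstituted alkene under neutral conditions; the new C6 centre is of no consequence because it is enolised in step 7.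

Step 6
Reactants: 9 methyl (1R,3aR,4R,7aS)-1,4-dihydroxy-1,4-dimethyloctahydro-1H-indene-6-carboxylate
Product: 10 methyl (1R,3aR,4R,7aS)-1,4-dimethyl-1,4-bis(triethylsilyloxy)octahydro-1H-indene-6-carboxylate
Conditions: Et3SiOTf (3 equiv), 2,6-lutidine (5 equiv), CH2Cl2, 0 °C to rt
Reagents that add atoms: triethylsilyl trifluoromethanesulfonate, CC[Si](CC)(CC)OS(=O)(=O)C(F)(F)F
Why: A silyl triflate with a hindered pyridine base silylates both tertiary alcohols, so that no alkoxide can compete for the acid chloride or quench the carbanions of step 7.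

Step 7
Reactants: 10 methyl (1R,3aR,4R,7aS)-1,4-dimethyl-1,4-bis(triethylsilyloxy)octahydro-1H-indene-6-carboxylate; 11 3,5-dimethyl-1,2-oxazole-4-carbonyl chloride
Product: 13 (1'R,3a'R,4'R,5R,7a'S)-1',3,4'-trimethyl-1',4'-bis(triethylsilyloxy)-1',2',3',3a',4',5',7',7a'-octahydro-7H-spiro[1,2-benzoxazole-5,6'-indene]-4,6-dione, via β-keto ester 12 (not isolated)
Conditions: LiN(iPr)2 (LDA, 1.1 equiv), THF, −78 to −40 °C; 11 (1.05 equiv), −78 °C; then LiN(SiMe3)2 (LiHMDS, 3 equiv), −78 to 0 °C
Reagents that add atoms: 3,5-dimethyl-1,2-oxazole-4-carbonyl chloride (11), Cc1noc(C)c1C(=O)Cl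
Why: LDA forms the exocyclic lithium ester enolate of 10, which is C-acylated by acid chloride 11 (ester enolate acylation, a crossed Claisen reaction) to give β-keto ester 12 and the C1–C2 bond of ring A. The electrophile should approach C6' on the equatorial face, because the axial face is shielded by the axial C4' methyl and the axial H-7a' of the rigid trans-hydrindane chair; the ketone therefore ends equatorial and the ester axial, which is the required spiro configuration (the control known for cyclohexanecarboxylate enolates that carry a 3-axial methyl). LiHMDS then removes a proton from the isoxazole 5-methyl, which is vinylogously acidified by the 4-acyl group (lateral metalation of 5-methylisoxazoles), and the dienolate carbon attacks the ester carbonyl in a Dieckmann-type 6-(enolendo)-exo-trig closure that forms the C5–C6 bond of ring A and expels methoxide. Deprotonation of the new methylene of 13, which lies between a ketone and the heteroarene, makes the closure irreversible. The step needs C- over O-acylation (lithium enolate, acid chloride, low temperature), equatorial attack (secured by the axial methyl) and metalation of the 5- rather than the 3-methyl (only the 5-methyl is conjugated to the carbonyl).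

Step 8
Reactants: 13 (1'R,3a'R,4'R,5R,7a'S)-1',3,4'-trimethyl-1',4'-bis(triethylsilyloxy)-1',2',3',3a',4',5',7',7a'-octahydro-7H-spiro[1,2-benzoxazole-5,6'-indene]-4,6-dione; 14 1-bromo-3-methylbut-2-ene (prenyl bromide)
Product: 15 (1'R,3a'R,4'R,5R,7a'S)-1',3,4'-trimethyl-7,7-bis(3-methylbut-2-en-1-yl)-1',4'-bis(triethylsilyloxy)-1',2',3',3a',4',5',7',7a'-octahydro-7H-spiro[1,2-benzoxazole-5,6'-indene]-4,6-dione
Conditions: NaH (2.5 equiv), 14 (3 equiv), THF, 0 to 40 °C
Reagents that add atoms: 1-bromo-3-methylbut-2-ene (14), CC(C)=CCBr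
Why: C7 is the only enolisable position of 13 (its enolate is conjugated with the isoxazole), so two successive SN2 C-alkylations by the soft allylic bromide should build the diprenyl quaternary carbon, while the isoxazole keeps the masked acetyl enol from O-alkylation; no stereocentre is formed.

Step 9
Reactants: 15 (1'R,3a'R,4'R,5R,7a'S)-1',3,4'-trimethyl-7,7-bis(3-methylbut-2-en-1-yl)-1',4'-bis(triethylsilyloxy)-1',2',3',3a',4',5',7',7a'-octahydro-7H-spiro[1,2-benzoxazole-5,6'-indene]-4,6-dione
Product: 17 (1R,1'R,3a'R,4'R,7a'S)-3-acetyl-4-hydroxy-1',4'-dimethyl-5,5-bis(3-methylbut-2-en-1-yl)-1',4'-bis(triethylsilyloxy)-1',2',3',3a',4',5',7',7a'-octahydrospiro[cyclohex-3-ene-1,6'-indene]-2,6-dione, via enaminone 16 (not isolated)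
Conditions: Mo(CO)6 (1.2 equiv), MeCN/H2O (10:1), 80 °C; then NaOH (1 M aq), EtOH, 60 °C; HCl (1 M) to pH 3
Reagents that add atoms: water, O
Why: Mo(CO)6 in wet acetonitrile cleaves the isoxazole N–O bond reductively without reducing the prenyl alkenes, and hydroxide then hydrolyses the doubly acyl-activated enaminone by addition–elimination to release the acetyl enol of the β-triketone; no stereocentre is touched.

Step 10
Reactants: 17 (1R,1'R,3a'R,4'R,7a'S)-3-acetyl-4-hydroxy-1',4'-dimethyl-5,5-bis(3-methylbut-2-en-1-yl)-1',4'-bis(triethylsilyloxy)-1',2',3',3a',4',5',7',7a'-octahydrospiro[cyclohex-3-ene-1,6'-indene]-2,6-dione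
Product: 18 (1R,1'R,3a'R,4'R,7a'S)-3-acetyl-1',4,4'-trihydroxy-1',4'-dimethyl-5,5-bis(3-methylbut-2-en-1-yl)-1',2',3',3a',4',5',7',7a'-octahydrospiro[cyclohex-3-ene-1,6'-indene]-2,6-dione (CNP0266834.2)
Conditions: HF·pyridine, pyridine, THF, 0 °C to rt
Reagents that add atoms: none
Why: Fluoride cleaves the two tertiary triethylsilyl ethers under buffered conditions that should neither dehydrate the tertiary alcohols nor cyclise the prenyl groups onto the enol.

**Compound list**

1 | (R)-linalool, (3R)-3,7-dimethylocta-1,6-dien-3-ol | CC(C)=CCC[C@@](C)(O)C=C | starting material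
2 | (2E,6R)-2,6-dimethylocta-2,7-diene-1,6-diol | OC/C(C)=C/CC[C@@](C)(O)C=C | intermediate
3 | methyl (triphenylphosphoranylidene)acetate | COC(=O)C=P(c1ccccc1)(c1ccccc1)c1ccccc1 | starting material
4 | (2E,6R)-6-hydroxy-2,6-dimethylocta-2,7-dienal | O=C/C(C)=C/CC[C@@](C)(O)C=C | intermediate
5 | methyl (2E,4E,8R)-8-hydroxy-4,8-dimethyldeca-2,4,9-trienoate | COC(=O)/C=C/C(C)=C/CC[C@@](C)(O)C=C | intermediate
6 | methyl (1R,3aR,6S,7aS)-1-hydroxy-1,4-dimethyl-2,3,3a,6,7,7a-hexahydro-1H-indene-6-carboxylate (trans-fused; ester cis to C3) | COC(=O)[C@H]1C[C@H]2[C@@H](CC[C@@]2(C)O)C(C)=C1 | intermediate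
7 | methyl (1R,3aR,4S,5R,6S,7aS)-4,5-epoxy-1-hydroxy-1,4-dimethyloctahydro-1H-indene-6-carboxylate (epoxide on the face of H-3a) | COC(=O)[C@H]1C[C@H]2[C@@H](CC[C@@]2(C)O)[C@]3(C)O[C@H]13 | intermediate
8 | methyl (1R,3aR,4S,7aS)-1,4-dihydroxy-1,4-dimethyl-2,3,3a,4,7,7a-hexahydro-1H-indene-6-carboxylate | COC(=O)C1=C[C@@](C)(O)[C@@H]2CC[C@@](C)(O)[C@H]2C1 | intermediate
9 | methyl (1R,3aR,4R,7aS)-1,4-dihydroxy-1,4-dimethyloctahydro-1H-indene-6-carboxylate (C6 not defined) | COC(=O)C1C[C@H]2[C@@H](CC[C@@]2(C)O)[C@](C)(O)C1 | intermediate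
10 | methyl (1R,3aR,4R,7aS)-1,4-dimethyl-1,4-bis(triethylsilyloxy)octahydro-1H-indene-6-carboxylate (C6 not defined) | COC(=O)C1C[C@H]2[C@@H](CC[C@@]2(C)O[Si](CC)(CC)CC)[C@](C)(O[Si](CC)(CC)CC)C1 | intermediate
11 | 3,5-dimethyl-1,2-oxazole-4-carbonyl chloride | Cc1noc(C)c1C(=O)Cl | starting material
12 | methyl (1R,3aR,4R,6S,7aS)-6-(3,5-dimethyl-1,2-oxazole-4-carbonyl)-1,4-dimethyl-1,4-bis(triethylsilyloxy)octahydro-1H-indene-6-carboxylate (ketone equatorial, ester axial) | COC(=O)[C@]1(C[C@H]2[C@@H](CC[C@@]2(C)O[Si](CC)(CC)CC)[C@](C)(O[Si](CC)(CC)CC)C1)C(=O)c1c(C)noc1C | intermediate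
13 | (1'R,3a'R,4'R,5R,7a'S)-1',3,4'-trimethyl-1',4'-bis(triethylsilyloxy)-1',2',3',3a',4',5',7',7a'-octahydro-7H-spiro[1,2-benzoxazole-5,6'-indene]-4,6-dione | Cc1noc2CC(=O)[C@]3(C[C@H]4[C@@H](CC[C@@]4(C)O[Si](CC)(CC)CC)[C@](C)(O[Si](CC)(CC)CC)C3)C(=O)c12 | intermediate
14 | 1-bromo-3-methylbut-2-ene (prenyl bromide) | CC(C)=CCBr | starting material
15 | (1'R,3a'R,4'R,5R,7a'S)-1',3,4'-trimethyl-7,7-bis(3-methylbut-2-en-1-yl)-1',4'-bis(triethylsilyloxy)-1',2',3',3a',4',5',7',7a'-octahydro-7H-spiro[1,2-benzoxazole-5,6'-indene]-4,6-dione | Cc1noc2C(CC=C(C)C)(CC=C(C)C)C(=O)[C@]3(C[C@H]4[C@@H](CC[C@@]4(C)O[Si](CC)(CC)CC)[C@](C)(O[Si](CC)(CC)CC)C3)C(=O)c12 | intermediate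
16 | (1R,1'R,3a'R,4'R,7a'S)-3-(1-aminoethylidene)-1',4'-dimethyl-5,5-bis(3-methylbut-2-en-1-yl)-1',4'-bis(triethylsilyloxy)octahydrospiro[cyclohexane-1,6'-indene]-2,4,6-trione | CC(N)=C1C(=O)C(CC=C(C)C)(CC=C(C)C)C(=O)[C@]2(C[C@H]3[C@@H](CC[C@@]3(C)O[Si](CC)(CC)CC)[C@](C)(O[Si](CC)(CC)CC)C2)C1=O | intermediate
17 | (1R,1'R,3a'R,4'R,7a'S)-3-acetyl-4-hydroxy-1',4'-dimethyl-5,5-bis(3-methylbut-2-en-1-yl)-1',4'-bis(triethylsilyloxy)-1',2',3',3a',4',5',7',7a'-octahydrospiro[cyclohex-3-ene-1,6'-indene]-2,6-dione | CC(=O)C1=C(O)C(CC=C(C)C)(CC=C(C)C)C(=O)[C@]2(C[C@H]3[C@@H](CC[C@@]3(C)O[Si](CC)(CC)CC)[C@](C)(O[Si](CC)(CC)CC)C2)C1=O | intermediate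
18 | (1R,1'R,3a'R,4'R,7a'S)-3-acetyl-1',4,4'-trihydroxy-1',4'-dimethyl-5,5-bis(3-methylbut-2-en-1-yl)-1',2',3',3a',4',5',7',7a'-octahydrospiro[cyclohex-3-ene-1,6'-indene]-2,6-dione | CC(=O)C1=C(O)C(CC=C(C)C)(CC=C(C)C)C(=O)[C@]2(C[C@H]3[C@@H](CC[C@@]3(C)O)[C@](C)(O)C2)C1=O | target

Total step count: 10. Longest linear sequence: 10 steps, from (R)-linalool.

**Steps most likely to fail**

Step 7. The hindered, fully substituted ester enolate may be O-acylated instead of C-acylated, or the acidic 5-methyl of the acid chloride may quench it by proton transfer. The fallback sets out from 10 and forms the C1–C2 bond by an aldol addition: the same lithium enolate is added to 3,5-dimethyl-1,2-oxazole-4-carbaldehyde (same equatorial approach), which should give the β-hydroxy ester F1. Dess–Martin oxidation then gives β-keto ester 12, now isolated, and the ring is closed in a separate operation with LiN(SiMe3)2 in THF. The route is rejoined at 13.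

Step 8. The second alkylation has to form a quaternary carbon next to a ketone that is flanked by the spiro centre, so O-alkylation or arrest after one prenyl group may take over. The fallback sets out from 13 and uses a smaller electrophile delivered through a π-allyl complex: Tsuji–Trost diallylation (Pd(PPh3)4, allyl methyl carbonate, THF, 60 °C) should give the 7,7-diallyl ketone F2. Double cross-metathesis with 2-methylbut-2-ene (second-generation Grubbs catalyst) then turns both allyl groups into prenyl groups. The route is rejoined at 15.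

Step 9. The doubly acyl-stabilised primary enaminone may resist hydrolysis, and forcing base may open the non-enolisable 1,3-diketone of the diprenylated ring by retro-Claisen cleavage. The fallback sets out from 13, before prenylation, where ring A still has its C5 methylene and is protected against retro-Claisen cleavage as a fully delocalised enolate. N–O cleavage with Mo(CO)6 in wet MeCN gives the unprenylated enaminone F3, and hot aqueous NaOH hydrolyses it to the unprenylated acetyl trione F4. The C5 methylene of F4 is then diprenylated in the manner known for acylphloroglucinols (14, NaOMe, MeOH, 0 °C). The route is rejoined at 17.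

**Further compounds**

F1 | step 7 | methyl (1R,3aR,4R,6S,7aS)-6-[(3,5-dimethyl-1,2-oxazol-4-yl)(hydroxy)methyl]-1,4-dimethyl-1,4-bis(triethylsilyloxy)octahydro-1H-indene-6-carboxylate (carbinol epimers) | COC(=O)[C@]1(C[C@H]2[C@@H](CC[C@@]2(C)O[Si](CC)(CC)CC)[C@](C)(O[Si](CC)(CC)CC)C1)C(O)c1c(C)noc1C
F2 | step 8 | (1'R,3a'R,4'R,5R,7a'S)-1',3,4'-trimethyl-7,7-di(prop-2-en-1-yl)-1',4'-bis(triethylsilyloxy)-1',2',3',3a',4',5',7',7a'-octahydro-7H-spiro[1,2-benzoxazole-5,6'-indene]-4,6-dione | Cc1noc2C(CC=C)(CC=C)C(=O)[C@]3(C[C@H]4[C@@H](CC[C@@]4(C)O[Si](CC)(CC)CC)[C@](C)(O[Si](CC)(CC)CC)C3)C(=O)c12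
F3 | step 9 | (1R,1'R,3a'R,4'R,7a'S)-3-(1-aminoethylidene)-1',4'-dimethyl-1',4'-bis(triethylsilyloxy)octahydrospiro[cyclohexane-1,6'-indene]-2,4,6-trione | CC(N)=C1C(=O)CC(=O)[C@]2(C[C@H]3[C@@H](CC[C@@]3(C)O[Si](CC)(CC)CC)[C@](C)(O[Si](CC)(CC)CC)C2)C1=O
F4 | step 9 | (1R,1'R,3a'R,4'R,7a'S)-3-acetyl-4-hydroxy-1',4'-dimethyl-1',4'-bis(triethylsilyloxy)-1',2',3',3a',4',5',7',7a'-octahydrospiro[cyclohex-3-ene-1,6'-indene]-2,6-dione | CC(=O)C1=C(O)CC(=O)[C@]2(C[C@H]3[C@@H](CC[C@@]3(C)O[Si](CC)(CC)CC)[C@](C)(O[Si](CC)(CC)CC)C2)C1=O
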